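## Structural features

Gustastatin (19) is an achiral depside built from two benzene rings and two identical 2-oxoheptyl chains, so no stereocentre has to be set or relayed. Ring A is a 2-hydroxy-4-methoxy-6-(2-oxoheptyl)benzoyl unit and ring B is a methyl 2-methoxy-6-(2-oxoheptyl)benzoate; they are joined only by the ester between the carboxyl carbon on C1 of ring A and the oxygen on C4 of ring B. Both rings have the orsellinate pattern (carboxyl at C1, oxygen at C2 and C4, carbon at C6), but the oxygens are differentiated in opposite senses: ring A keeps a chelated 2-hydroxyl and is methylated on O4, ring B is methylated on O2 and acylated on O4. The fragile parts are the aryl ester, whose leaving group is a phenol made acidic by a para ester, and the two ArCH2C(=O) ketones, each ortho to an ester carbonyl and able to close onto it as an enol to give an isocoumarin. The real difficulty is the depside bond: the ring A acid is 2,6-disubstituted, its own side-chain ketone intercepts any activated carboxyl, and the ring B phenol is a poor nucleophile. The feature that removes this difficulty is that the ester carbonyl, ring A atoms C1 to C6 and the side chain form one unbroken 1,3-oxygenated chain (ester C=O, C1, C2–O, C3, C4–O, C5, C6, CH2, C=O, pentyl), a hexanoyl-started pentaketide. Ring A can therefore be folded from a linear aryl 3,5,7-trioxooctanoate already esterified to ring B, by one aldol bond between ring atoms C1 and C6 (chain atoms C2 and C7), provided the ninth chain carbon stays a dioxolane so that it cannot act as a second aldol acceptor.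

## Logic of the disconnections

19 to 18. The four C–O bonds of two dioxolanes are put back on the two ketones. A free ArCH2C(=O) ketone next to an ester is the origin of isocoumarin formation and, in ring A, of a second aldol pathway, so both ketones stay masked while bases, heat and nucleophiles are in use. The gain is that every earlier intermediate carries only inert ketals. The demand is a hydrolysis mild enough to leave the depside ester and the freshly freed keto esters untouched.

18 to 17. The O–CH3 bond on O4 of ring A is cut. The aromatisation necessarily delivers both ring A oxygens as hydroxyls, and they differ sharply: the 2-hydroxyl is held in a hydrogen bond to the ester carbonyl, the 4-hydroxyl is free and more acidic. The gain is that no oxygen has to be differentiated in the open chain. The demand is a methylating agent that reacts only with the free acidic phenol and brings no nucleophile for the aryl ester.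

17 to 15. The bond between ring A atoms C1 and C6 is cut and the ring is unfolded to the open chain. This turns an aromatic ring with a hindered acyl bond to ring B into a chain that already hangs on ring B through an unhindered β-keto ester. The gain is one ring and the whole problem of the hindered acid. The demand is that the forward aldol outruns Claisen closure onto the aryl ester and loss of the ring B phenoxide, and that C9 stays masked.

15 to 6 and 13. The ester C(=O)–O bond is cut, giving phenol 13 and acylketene 14, whose stable equivalent is 6. An acylketene acylates a hydroxyl group without activating agent, base or steric penalty, and the dioxinone releases it on heating. The gain is two fragments of similar size. The demand is that the weakly nucleophilic phenol captures 14 faster than the enol oxygen of 14 does.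

6 to 2 and 5. The C–C bond between the outer CH2 of the dioxinone side chain and the next carbonyl is cut. This corresponds to acylation of the terminal carbon of the dianion of 2, its most reactive site, by an acyl donor that stops at the ketone stage. The gain is that 6 comes from two small pieces. The demand is clean dianion formation, an amide that is not enolised, and a ketal that survives strong base.

2 to 1, and 5 to 4 to 3. In 2 the bond between the CH2 and the acetyl carbonyl is cut (acylation of the dienolate of 1). In 5 the amide C–N bond is cut back to ester 4, and the ketal C–O bonds back to 3. The ketal is placed on the β-keto ester at the outset, where ketone and ester are easily told apart. The same group later blocks the second aldol, so it costs no extra step.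

13 to 12 to 11. The O–CH2Ph bond is restored and then the dioxolane C–O bonds are cut. The phenol needed for the union must be covered during the strongly basic chain extension, and benzyl is removed by neutral hydrogenation that touches neither ketal nor ester. The demand is a ketalisation of 11 that does not lactonise the ketone onto the ortho ester.

11 to 9 and 10. The benzylic CH2–C(=O) bond is cut. The ortho-toluate methyl group is the one acidic C–H of 9, and its anion takes up the whole hexanoyl unit in one step. The demand is that the lithiated species is acylated by 10 faster than it condenses with the ester of unreacted 9.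

9 to 8 to 7. The O–CH3 bond on O2 and then the O–CH2Ph bond on O4 are cut. In the forward sense the free 4-hydroxyl is benzylated first and the chelated 2-hydroxyl is then methylated under more forcing conditions. The gain is commercial 7, which holds all ring B carbons except the hexanoyl unit. The demand is selectivity in the first alkylation.

## Other disconnections considered

Alternative 1: The cut falls in ring B and removes both ortho carbon substituents at once: the bond from ring carbon C6 to the benzylic CH2 and the bond from ring carbon C1 to the ester carbonyl. In the forward direction fluoride would release the aryne 5-(benzyloxy)-3-methoxybenzyne A2 from the silyl triflate 5-(benzyloxy)-3-methoxy-2-(trimethylsilyl)phenyl trifluoromethanesulfonate A1. The carbanion of dimethyl malonate A3 should add at the aryne carbon remote from the methoxy group. The aryl anion, held next to the methoxy group, should then attack a malonate carbonyl and fragment, moving a methoxycarbonyl group to the ring and giving methyl 4-(benzyloxy)-2-methoxy-6-(2-methoxy-2-oxoethyl)benzoate A4.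
- In its favour: two carbon–carbon bonds form in one operation, the methoxy group sets the regiochemistry, and no benzylic carbanion is present that could condense with its own ester. On bonds formed per step and on freedom from self-condensation it is better than step 7.
- Against it here: A1 needs a multistep synthesis of its own, longer than the two alkylations that lead to 9. A4 carries an acetate ester where 11 has a pentyl ketone, so the aliphatic ester must be hydrolysed selectively, converted to an N-methoxy-N-methylamide and treated with a pentyl organometallic. A β-keto ester cannot be inserted instead, because its acyl group rather than the alkoxycarbonyl group would move to the ring.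
- Comparison: structurally it touches only ring B, the easier half, and leaves the depside bond and ring A unsolved. Mechanistically it is a polar aryne insertion against a lateral lithiation, and both are equally free of stereochemical questions. In step count it should be longer for ring B than the sequence 7 to 11.

Alternative 2: The cut is the bond between ring A carbon C6 and the side-chain CH2, made by C–H functionalisation, with a lactone as a temporary ring. In the forward direction 2-(benzyloxy)-4-methoxybenzoic acid A5 and the hexanoyl sulfoxonium ylide 1-[dimethyl(oxo)-λ6-sulfanylidene]heptan-2-one A6 would couple under catalysis by a pentamethylcyclopentadienyl complex of trivalent rhodium with an acetate base. Carboxylate-directed ortho metalation, carbene formation from the ylide, migratory insertion, protonation and cyclodehydration should give 8-(benzyloxy)-6-methoxy-3-pentyl-1H-isochromen-1-one A7.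
- In its favour: both partners are one or two steps from commercial materials, only one ortho C–H is free so the regiochemistry is certain, and the metal is catalytic. The ring A oxygens are differentiated from the start (methyl on O4, benzyl on O2). On step count to the ring A carbon skeleton and on the oxygen pattern it is better than the chosen plan, which needs a selective methylation.
- Against it here: A7 is the very lactone into which ring A collapses whenever its carboxyl is activated next to the free ketone. To go on to 19 the lactone must be opened, the ketone masked in the open form, and a 2,6-disubstituted acid esterified with the deactivated phenol 13. Direct opening of A7 by the phenoxide of 13 is uphill, because the enolate so formed can re-close and expel the phenoxide.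
- Comparison: the carbon skeleton is reached faster, but the depside C(=O)–O bond, the real difficulty, is postponed and not solved. The chosen plan forms that bond first on an unhindered β-keto ester and never handles the acid. Mechanistically it is C–H activation against an aldol, with no stereochemical issue on either side. Over the whole route the step count is expected to be higher once opening, masking, esterification and debenzylation are added.

Alternative 3: The cut removes two ring A bonds, C1–C2 and C5–C6, in a [4+2] sense. In the forward direction 1,3-dimethoxy-1-(trimethylsilyloxy)buta-1,3-diene A9 would add to the triple bond of the ring B aryl ynoate 3-methoxy-4-(methoxycarbonyl)-5-[(2-pentyl-1,3-dioxolan-2-yl)methyl]phenyl 4-(2-pentyl-1,3-dioxolan-2-yl)but-2-ynoate A8, the nucleophilic CH2 terminus of the diene bonding to the β-carbon of the ynoate. Loss of methanol and of the silyl group would aromatise the adduct to gustastatin bis-dioxolane A10, which is the same compound as 18.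
- In its favour: ring A is again built on a finished ester, so on the central point of avoiding the hindered acid it is the equal of the chosen plan. It is better on oxygen differentiation, since the 4-methoxy and 2-hydroxy groups arrive in place and the selective methylation of step 12 is not needed. It also forms two ring bonds in one step against one.
- Against it here: A8 needs a 4-substituted but-2-ynoic acid with a ketal next to the propargylic CH2, which can isomerise to an allenoate, and this acid must be esterified with the poor nucleophile 13. Aryl ynoates are strong conjugate acceptors for phenols. Cycloadditions of β-alkyl ynoates with such ketene acetal dienes need heat and can divert to stepwise conjugate addition or to attack of the diene on the aryl ester. The diene is moisture sensitive.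
- Comparison: the step count should be close to that of the chosen plan, a step shorter after ring formation and longer before it. The chosen plan draws all ring A carbons from two cheap pieces (1 and 3) and forms the ester through a neutral acylketene, which is judged the more dependable entry.

Key step: step 11

Remark on the chemistry: commercial N-methoxy-N-methylhexanamide and commercial solutions of LiN(i-Pr)2, LiN(SiMe3)2 and Me3SiCHN2 are assumed; chain atoms of 15 are counted C1 (ester carbonyl) to C8, and the two stereocentres of 16 are transient, unassigned and erased by aromatisation.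

## Route

Step 1
Reactants: 1 2,2,6-trimethyl-4H-1,3-dioxin-4-one
Product: 2 2,2-dimethyl-6-(2-oxopropyl)-4H-1,3-dioxin-4-one
Conditions: LiN(SiMe3)2, THF, −78 °C; AcCl (0.5 equiv), −78 °C; aq NH4Cl
Reagents that add atoms: acetyl chloride CC(Cl)=O
Why: γ-Deprotonation gives the lithium dienolate, which is C-acylated at the exocyclic carbon (Claisen-type acylation of a vinylogous ester enolate); half an equivalent of acetyl chloride is used because 2 is more acidic than 1 and consumes a second dienolate.

Step 2
Reactants: 3 methyl 3-oxooctanoate
Product: 4 methyl 2-(2-pentyl-1,3-dioxolan-2-yl)acetate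
Conditions: HOCH2CH2OH, p-TsOH (cat.), toluene, reflux, azeotropic removal of water
Reagents that add atoms: ethylene glycol OCCO
Why: Acid-catalysed ketalisation of the ketone, which is far more electrophilic than the ester; removal of water drives the equilibrium.

Step 3
Reactants: 4 methyl 2-(2-pentyl-1,3-dioxolan-2-yl)acetate
Product: 5 N-methoxy-N-methyl-2-(2-pentyl-1,3-dioxolan-2-yl)acetamide
Conditions: MeNH(OMe)·HCl, i-PrMgCl, THF, −20 → 0 °C
Reagents that add atoms: N,O-dimethylhydroxylamine hydrochloride CNOC.Cl
Why: The chloromagnesium amide made in the flask adds to the ester and the chelated tetrahedral intermediate collapses to the amide (direct aminolysis of an ester to an N-methoxy-N-methylamide); the ketal is inert to these basic conditions.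

Step 4
Reactants: 2 2,2-dimethyl-6-(2-oxopropyl)-4H-1,3-dioxin-4-one; 5 N-methoxy-N-methyl-2-(2-pentyl-1,3-dioxolan-2-yl)acetamide
Product: 6 6-[2,4-dioxo-5-(2-pentyl-1,3-dioxolan-2-yl)pentyl]-2,2-dimethyl-4H-1,3-dioxin-4-one
Conditions: LiN(i-Pr)2 (2.1 equiv per 2), THF, −78 → −40 °C; then 5, −78 → −30 °C; aq NH4Cl
Reagents that add atoms: none
Why: Double deprotonation of 2 gives a dianion that reacts at its terminal, most basic carbon (Claisen-type C-acylation of a 1,3-dicarbonyl dianion); the chelated adduct of the N-methoxy-N-methylamide releases the ketone only on work-up, so neither over-addition nor quenching of the dianion by the product should occur.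

Step 5
Reactants: 7 methyl 2,4-dihydroxy-6-methylbenzoate (methyl orsellinate)
Product: 8 methyl 4-(benzyloxy)-2-hydroxy-6-methylbenzoate
Conditions: BnBr (1.05 equiv), K2CO3, acetone, reflux
Reagents that add atoms: benzyl bromide BrCc1ccccc1
Why: Williamson etherification; the 4-hydroxyl is the more acidic and accessible one, while the 2-hydroxyl is held in a hydrogen bond to the ester carbonyl and should stay free.

Step 6
Reactants: 8 methyl 4-(benzyloxy)-2-hydroxy-6-methylbenzoate
Product: 9 methyl 4-(benzyloxy)-2-methoxy-6-methylbenzoate
Conditions: MeI, K2CO3, DMF, 50 °C
Reagents that add atoms: iodomethane CI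
Why: Williamson etherification of the remaining chelated phenol, for which the dipolar solvent, excess iodomethane and mild heating should suffice.

Step 7
Reactants: 9 methyl 4-(benzyloxy)-2-methoxy-6-methylbenzoate; 10 N-methoxy-N-methylhexanamide
Product: 11 methyl 4-(benzyloxy)-2-methoxy-6-(2-oxoheptyl)benzoate
Conditions: LiN(i-Pr)2 (1.3 equiv), THF, −78 °C; then 10, −78 °C; aq NH4Cl at −78 °C
Reagents that add atoms: none
Why: Lateral lithiation of the ortho-toluate methyl group (anion stabilised by the ortho ester) followed by acylation with the N-methoxy-N-methylamide; the stable tetrahedral adduct and a cold quench should prevent double addition and closure onto the ester.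

Step 8
Reactants: 11 methyl 4-(benzyloxy)-2-methoxy-6-(2-oxoheptyl)benzoate
Product: 12 methyl 4-(benzyloxy)-2-methoxy-6-[(2-pentyl-1,3-dioxolan-2-yl)methyl]benzoate
Conditions: Me3SiOCH2CH2OSiMe3, Me3SiOTf (cat.), CH2Cl2, −78 → 0 °C; Et3N quench
Reagents that add atoms: 1,2-bis(trimethylsilyloxy)ethane C[Si](C)(C)OCCO[Si](C)(C)C
Why: Silyl-triflate-catalysed ketalisation with the bis-silyl ether of ethylene glycol, driven by formation of hexamethyldisiloxane; the cold, aprotic, water-free medium should avoid both transesterification and enol lactonisation onto the ortho ester.

Step 9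
Reactants: 12 methyl 4-(benzyloxy)-2-methoxy-6-[(2-pentyl-1,3-dioxolan-2-yl)methyl]benzoate
Product: 13 methyl 4-hydroxy-2-methoxy-6-[(2-pentyl-1,3-dioxolan-2-yl)methyl]benzoate
Conditions: H2 (1 atm), 10% Pd/C, EtOAc, rt
Reagents that add atoms: none
Why: Catalytic hydrogenolysis of the benzyl aryl ether under neutral conditions, which leave the dioxolane, the methyl ether and the ester untouched.

Step 10
Reactants: 6 6-[2,4-dioxo-5-(2-pentyl-1,3-dioxolan-2-yl)pentyl]-2,2-dimethyl-4H-1,3-dioxin-4-one; 13 methyl 4-hydroxy-2-methoxy-6-[(2-pentyl-1,3-dioxolan-2-yl)methyl]benzoate
Product: 15 3-methoxy-4-(methoxycarbonyl)-5-[(2-pentyl-1,3-dioxolan-2-yl)methyl]phenyl 3,5,7-trioxo-8-(2-pentyl-1,3-dioxolan-2-yl)octanoate, via acylketene 14 (not isolated)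
Conditions: toluene (concentrated), 110 °C, N2 sweep to remove acetone; crude used directly
Reagents that add atoms: none
Why: Thermal retro-[4+2] fragmentation of the dioxinone releases acetone and acylketene 14, and the phenol O–H adds across the ketene to give the aryl β-keto ester (acylketene trapping by a hydroxyl nucleophile); no base or activating agent is present, so ketals and esters should survive.

Step 11
Reactants: 15 3-methoxy-4-(methoxycarbonyl)-5-[(2-pentyl-1,3-dioxolan-2-yl)methyl]phenyl 3,5,7-trioxo-8-(2-pentyl-1,3-dioxolan-2-yl)octanoate
Product: 17 3-methoxy-4-(methoxycarbonyl)-5-[(2-pentyl-1,3-dioxolan-2-yl)methyl]phenyl 2,4-dihydroxy-6-[(2-pentyl-1,3-dioxolan-2-yl)methyl]benzoate, via aldol adduct 16 (not isolated)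
Conditions: Et3N, CH2Cl2, 0 °C → rt; pH 6 buffer work-up
Reagents that add atoms: none
Why: Et3N reversibly ionises the doubly activated C2 methylene of 15 (between the aryl ester and the C3 ketone); the enolate carbon attacks the C7 ketone to give aldol 16, which loses water by an E1cB path and tautomerises at C3 and C5 to the resorcylate, so that the new C2–C7 bond becomes the C1–C6 bond of ring A. The closest known reaction type is the base-mediated aldol cyclisation–dehydration of 3,5,7-trioxo esters obtained by acylketene trapping, which gives 6-substituted 2,4-dihydroxybenzoates. Ring A closes by a 6-exo-trig attack on the C7 carbonyl; the C2=C3 enol double bond lies inside the new ring, so the mode is 6-(enolendo)-exo-trig (enolexo only if the ester enolate is drawn), and it is allowed either way. No stereocentre is created in 17; the two of 16 are erased by aromatisation, which also makes the sequence irreversible. Three side paths have to be beaten: Claisen attack of C6 on the aryl ester carbonyl, E1cB loss of the ring B phenoxide from the C2 enolate, and an aldol of C8 onto C3. A ketone is a better acceptor than an ester, a tertiary amine in CH2Cl2 supplies no alkoxide and is too weak to ionise the singly activated, neopentyl C8, and the intramolecular aldol should be fast at 0 °C, which together should keep the aryl ester intact. The dioxolane at C9 removes the only other six-membered aldol open to a doubly activated carbon (C4 onto C9).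

Step 12
Reactants: 17 3-methoxy-4-(methoxycarbonyl)-5-[(2-pentyl-1,3-dioxolan-2-yl)methyl]phenyl 2,4-dihydroxy-6-[(2-pentyl-1,3-dioxolan-2-yl)methyl]benzoate
Product: 18 3-methoxy-4-(methoxycarbonyl)-5-[(2-pentyl-1,3-dioxolan-2-yl)methyl]phenyl 2-hydroxy-4-methoxy-6-[(2-pentyl-1,3-dioxolan-2-yl)methyl]benzoate (gustastatin bis-dioxolane)
Conditions: Me3SiCHN2 (1.2 equiv), MeOH–toluene (1:4), 0 °C → rt
Reagents that add atoms: (trimethylsilyl)diazomethane C[Si](C)(C)C=[N+]=[N-]
Why: O-Methylation of a phenol by a diazoalkane: the free, acidic 4-hydroxyl protonates the reagent and is methylated, while the 2-hydroxyl, hydrogen-bonded to the ester carbonyl, should not react; the neutral medium carries no nucleophile strong enough for the hindered depside ester.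

Step 13
Reactants: 18 3-methoxy-4-(methoxycarbonyl)-5-[(2-pentyl-1,3-dioxolan-2-yl)methyl]phenyl 2-hydroxy-4-methoxy-6-[(2-pentyl-1,3-dioxolan-2-yl)methyl]benzoate
Product: 19 gustastatin, 3-methoxy-4-(methoxycarbonyl)-5-(2-oxoheptyl)phenyl 2-hydroxy-4-methoxy-6-(2-oxoheptyl)benzoate
Conditions: 1 M aq HCl–THF (1:3), rt, stopped at full conversion
Reagents that add atoms: water O
Why: Acid-catalysed hydrolysis of both dialkyl ketals; dilute acid at room temperature should leave the methyl ester, the methyl ethers and the hindered aryl ester intact, and a short contact time limits enol lactonisation of the freed ketones.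

## Compound list

1 | 2,2,6-trimethyl-4H-1,3-dioxin-4-one | CC1=CC(=O)OC(C)(C)O1 | starting material
2 | 2,2-dimethyl-6-(2-oxopropyl)-4H-1,3-dioxin-4-one | CC(=O)CC1=CC(=O)OC(C)(C)O1 | intermediate
3 | methyl 3-oxooctanoate | CCCCCC(=O)CC(=O)OC | starting material
4 | methyl 2-(2-pentyl-1,3-dioxolan-2-yl)acetate | CCCCCC1(CC(=O)OC)OCCO1 | intermediate
5 | N-methoxy-N-methyl-2-(2-pentyl-1,3-dioxolan-2-yl)acetamide | CCCCCC1(CC(=O)N(C)OC)OCCO1 | intermediate
6 | 6-[2,4-dioxo-5-(2-pentyl-1,3-dioxolan-2-yl)pentyl]-2,2-dimethyl-4H-1,3-dioxin-4-one | CCCCCC1(CC(=O)CC(=O)CC2=CC(=O)OC(C)(C)O2)OCCO1 | intermediate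
7 | methyl 2,4-dihydroxy-6-methylbenzoate (methyl orsellinate) | Cc1cc(O)cc(O)c1C(=O)OC | starting material
8 | methyl 4-(benzyloxy)-2-hydroxy-6-methylbenzoate | Cc1cc(OCc2ccccc2)cc(O)c1C(=O)OC | intermediate
9 | methyl 4-(benzyloxy)-2-methoxy-6-methylbenzoate | Cc1cc(OCc2ccccc2)cc(OC)c1C(=O)OC | intermediate
10 | N-methoxy-N-methylhexanamide | CCCCCC(=O)N(C)OC | starting material
11 | methyl 4-(benzyloxy)-2-methoxy-6-(2-oxoheptyl)benzoate | CCCCCC(=O)Cc1cc(OCc2ccccc2)cc(OC)c1C(=O)OC | intermediate
12 | methyl 4-(benzyloxy)-2-methoxy-6-[(2-pentyl-1,3-dioxolan-2-yl)methyl]benzoate | CCCCCC1(Cc2cc(OCc3ccccc3)cc(OC)c2C(=O)OC)OCCO1 | intermediate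
13 | methyl 4-hydroxy-2-methoxy-6-[(2-pentyl-1,3-dioxolan-2-yl)methyl]benzoate (ring B phenol) | CCCCCC1(Cc2cc(O)cc(OC)c2C(=O)OC)OCCO1 | intermediate
14 | 8-(2-pentyl-1,3-dioxolan-2-yl)oct-1-ene-1,3,5,7-tetraone (acylketene, not isolated) | CCCCCC1(CC(=O)CC(=O)CC(=O)C=C=O)OCCO1 | intermediate
15 | 3-methoxy-4-(methoxycarbonyl)-5-[(2-pentyl-1,3-dioxolan-2-yl)methyl]phenyl 3,5,7-trioxo-8-(2-pentyl-1,3-dioxolan-2-yl)octanoate | CCCCCC1(OCCO1)CC(=O)CC(=O)CC(=O)CC(=O)Oc1cc(CC2(CCCCC)OCCO2)c(C(=O)OC)c(OC)c1 | intermediate
16 | 3-methoxy-4-(methoxycarbonyl)-5-[(2-pentyl-1,3-dioxolan-2-yl)methyl]phenyl 2-hydroxy-4,6-dioxo-2-[(2-pentyl-1,3-dioxolan-2-yl)methyl]cyclohexane-1-carboxylate (aldol adduct, not isolated; two transient stereocentres, unassigned mixture) | CCCCCC1(OCCO1)CC2(O)CC(=O)CC(=O)C2C(=O)Oc3cc(CC4(CCCCC)OCCO4)c(C(=O)OC)c(OC)c3 | intermediate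
17 | 3-methoxy-4-(methoxycarbonyl)-5-[(2-pentyl-1,3-dioxolan-2-yl)methyl]phenyl 2,4-dihydroxy-6-[(2-pentyl-1,3-dioxolan-2-yl)methyl]benzoate | CCCCCC1(OCCO1)Cc1cc(O)cc(O)c1C(=O)Oc1cc(CC2(CCCCC)OCCO2)c(C(=O)OC)c(OC)c1 | intermediate
18 | 3-methoxy-4-(methoxycarbonyl)-5-[(2-pentyl-1,3-dioxolan-2-yl)methyl]phenyl 2-hydroxy-4-methoxy-6-[(2-pentyl-1,3-dioxolan-2-yl)methyl]benzoate | CCCCCC1(OCCO1)Cc1cc(OC)cc(O)c1C(=O)Oc1cc(CC2(CCCCC)OCCO2)c(C(=O)OC)c(OC)c1 | intermediate
19 | gustastatin | CCCCCC(=O)Cc1cc(OC)cc(O)c1C(=O)Oc1cc(CC(=O)CCCCC)c(C(=O)OC)c(OC)c1 | target

## Step count and least certain steps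

Total step count: 13. Longest linear sequence: 9 steps (7 → 8 → 9 → 11 → 12 → 13 → 15 → 17 → 18 → 19, steps 5 to 13).

Step 11 (key step). The most likely failure is fragmentation of the aryl ester. Once C2 is ionised, the enolate can expel the ring B phenoxide and regenerate 14, which then acylates its own enol oxygen, or C6 can attack the ester carbonyl in a Claisen closure. Both are helped by the good leaving group. The aldol may also stall before dehydration. Fallback: aromatise before the ester exists. From 6, Et3N in CH2Cl2 should close the ring onto the dioxinone itself (its α-carbon attacks the same ketone), giving 7-hydroxy-2,2-dimethyl-5-[(2-pentyl-1,3-dioxolan-2-yl)methyl]-4H-1,3-benzodioxin-4-one F1. MeI and K2CO3 in acetone methylate its only free hydroxyl, the other oxygen being locked in the acetonide, to give 7-methoxy-2,2-dimethyl-5-[(2-pentyl-1,3-dioxolan-2-yl)methyl]-4H-1,3-benzodioxin-4-one F2. Irradiation of F2 at 300 nm in CH2Cl2 with 13 should release acetone and a quinoketene that the phenol traps. The fallback sets out from 6 and returns at 18, replacing steps 10 to 12 by three operations.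

Step 10. Capture of 14 by the electron-poor phenol may be slow and reversible at 110 °C, so that intramolecular O-acylation by the chain enol or ketene oligomerisation drains the material. Adding Et3N to the cooled solution straight after thermolysis limits the time 15 spends hot. Fallback: trap with a better nucleophile and transfer the acyl group at room temperature. From 6, heating with 2-methylpropane-2-thiol in toluene should give S-tert-butyl 3,5,7-trioxo-8-(2-pentyl-1,3-dioxolan-2-yl)octanethioate F3. AgOCOCF3 (monovalent silver) with 13 and Na2HPO4 in THF at room temperature then activates the thioester towards the phenol. The fallback sets out from 6 and returns at 15.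

Step 13. After unmasking, the ring A ketone can enolise and close onto the depside carbonyl under acid, cleaving the ester with loss of the ring B phenol; stopping early leaves partial hydrolysis. Fallback: exchange deprotection instead of hydrolysis. From 18, catalytic iodine in dry acetone at room temperature transfers both glycol units to the solvent without water or Brønsted acid. It sets out from 18 and arrives at 19; no new compound is involved.

Step 4. The dianion of 2 is a delocalised, moderate nucleophile. Proton transfer from the α-methylene of 5, base-induced opening of the dioxolane, or simply low conversion may dominate. Fallback: aldol addition followed by oxidation. From 4, i-Bu2AlH in CH2Cl2 at −78 °C should give 2-(2-pentyl-1,3-dioxolan-2-yl)acetaldehyde F4. The dianion of 2 adds to this far more electrophilic partner to give racemic 6-[4-hydroxy-2-oxo-5-(2-pentyl-1,3-dioxolan-2-yl)pentyl]-2,2-dimethyl-4H-1,3-dioxin-4-one F5. 2-Iodoxybenzoic acid in DMSO at room temperature oxidises the β-hydroxy ketone. The fallback sets out from 4 and returns at 6.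

Step 7. The lithiated toluate may condense with the methyl ester of unreacted 9, or the tetrahedral adduct may close onto the ortho ester on warming, and either process lowers the return of 11. Step 8 shares the lactonisation risk. Fallback: build ring B by the same polyketide folding, which bypasses steps 5 to 8. From 6, heating with methanol in toluene at 110 °C gives (through 14) methyl 3,5,7-trioxo-8-(2-pentyl-1,3-dioxolan-2-yl)octanoate F6. Et3N aromatises it to methyl 2,4-dihydroxy-6-[(2-pentyl-1,3-dioxolan-2-yl)methyl]benzoate F7; an alkyl ester has no good leaving group, so the aryl ester side reactions do not apply. BnBr and K2CO3 give methyl 4-(benzyloxy)-2-hydroxy-6-[(2-pentyl-1,3-dioxolan-2-yl)methyl]benzoate F8, and MeI with K2CO3 in DMF methylates the chelated hydroxyl. The fallback sets out from 6 and returns at 12.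

## Further compounds

F1 | step 11 | 7-hydroxy-2,2-dimethyl-5-[(2-pentyl-1,3-dioxolan-2-yl)methyl]-4H-1,3-benzodioxin-4-one | CCCCCC1(OCCO1)Cc1cc(O)cc2OC(C)(C)OC(=O)c12
F2 | step 11 | 7-methoxy-2,2-dimethyl-5-[(2-pentyl-1,3-dioxolan-2-yl)methyl]-4H-1,3-benzodioxin-4-one | CCCCCC1(OCCO1)Cc1cc(OC)cc2OC(C)(C)OC(=O)c12
F3 | step 10 | S-tert-butyl 3,5,7-trioxo-8-(2-pentyl-1,3-dioxolan-2-yl)octanethioate | CCCCCC1(OCCO1)CC(=O)CC(=O)CC(=O)CC(=O)SC(C)(C)C
F0 | step 13 | none | none
F4 | step 4 | 2-(2-pentyl-1,3-dioxolan-2-yl)acetaldehyde | CCCCCC1(CC=O)OCCO1
F5 | step 4 | 6-[4-hydroxy-2-oxo-5-(2-pentyl-1,3-dioxolan-2-yl)pentyl]-2,2-dimethyl-4H-1,3-dioxin-4-one (racemic) | CCCCCC1(CC(O)CC(=O)CC2=CC(=O)OC(C)(C)O2)OCCO1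
F6 | step 7 | methyl 3,5,7-trioxo-8-(2-pentyl-1,3-dioxolan-2-yl)octanoate | CCCCCC1(OCCO1)CC(=O)CC(=O)CC(=O)CC(=O)OC
F7 | step 7 | methyl 2,4-dihydroxy-6-[(2-pentyl-1,3-dioxolan-2-yl)methyl]benzoate | CCCCCC1(OCCO1)Cc1cc(O)cc(O)c1C(=O)OC
F8 | step 7 | methyl 4-(benzyloxy)-2-hydroxy-6-[(2-pentyl-1,3-dioxolan-2-yl)methyl]benzoate | CCCCCC1(OCCO1)Cc1cc(OCc2ccccc2)cc(O)c1C(=O)OC
A1 | alternative 1 | 5-(benzyloxy)-3-methoxy-2-(trimethylsilyl)phenyl trifluoromethanesulfonate | COc1cc(OCc2ccccc2)cc(OS(=O)(=O)C(F)(F)F)c1[Si](C)(C)C
A2 | alternative 1 | 5-(benzyloxy)-3-methoxybenzyne | COC1=CC(OCc2ccccc2)=CC#C1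
A3 | alternative 1 | dimethyl malonate | COC(=O)CC(=O)OC
A4 | alternative 1 | methyl 4-(benzyloxy)-2-methoxy-6-(2-methoxy-2-oxoethyl)benzoate | COC(=O)Cc1cc(OCc2ccccc2)cc(OC)c1C(=O)OC
A5 | alternative 2 | 2-(benzyloxy)-4-methoxybenzoic acid | COc1ccc(C(=O)O)c(OCc2ccccc2)c1
A6 | alternative 2 | 1-[dimethyl(oxo)-λ6-sulfanylidene]heptan-2-one | CCCCCC(=O)C=S(C)(C)=O
A7 | alternative 2 | 8-(benzyloxy)-6-methoxy-3-pentyl-1H-isochromen-1-one | CCCCCC1=Cc2cc(OC)cc(OCc3ccccc3)c2C(=O)O1
A8 | alternative 3 | 3-methoxy-4-(methoxycarbonyl)-5-[(2-pentyl-1,3-dioxolan-2-yl)methyl]phenyl 4-(2-pentyl-1,3-dioxolan-2-yl)but-2-ynoate | CCCCCC1(OCCO1)CC#CC(=O)Oc1cc(CC2(CCCCC)OCCO2)c(C(=O)OC)c(OC)c1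
A9 | alternative 3 | 1,3-dimethoxy-1-(trimethylsilyloxy)buta-1,3-diene | C=C(OC)C=C(OC)O[Si](C)(C)C
A10 | alternative 3 | gustastatin bis-dioxolane (identical with 18) | CCCCCC1(OCCO1)Cc1cc(OC)cc(O)c1C(=O)Oc1cc(CC2(CCCCC)OCCO2)c(C(=O)OC)c(OC)c1
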